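A small charge of starting material goes two ways in this flask: to product with reagent in the reaction phase, and to quenched substrate with protic impurity.

in all of them: starting material 0.25 M; protic impurity 0.125 M

| flask | reagent in the second phase | remark | time | volume of the second phase over the first |
|---|---|---|---|---|
| delta | 0.14 M | run made earlier |  |  |
| flask | 0.275 M |  | 30 h | 1.0 |

delta run (percent of the starting material charged)

| time / h | product / % | starting material / % |
|---|---|---|
| 1.00 | 8.1 | 82.8 |
| 2.00 | 15.2 | 69.9 |
| 3.00 | 19.7 | 60.4 |
| 4.00 | 22.6 | 53.0 |
| 5.00 | 25.8 | 48.3 |
| 6.00 | 26.6 | 43.8 |

(standard deviation of a reading: 1 percentage point)

- in the second phase: reagent in the second phase; everything else is in the first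
- charges count per volume of the first phase; a concentration in a rate is the amount of a species over the volume of its own phase; every rate counts per litre of the first phase
- what may be going on: reagent in the reaction phase <-> reagent in the second phase; starting material + protic impurity -> quenched substrate; starting material + reagent in the reaction phase -> product; reagent in the reaction phase -> decomposed reagent
- the earlier runs hold the two phases in the same ratio of volumes as the flask asked about

- Monday's: doubling the transfer coefficient of the reagent in the second phase, all else as stated
- Friday's: doubling the amount of reagent in the second phase, all else as stated

* how much product there is at 30 h, in percent of the starting material charged
* the change that raises the amount of product at 30 h, in percent of the starting material charged most ("none" if none brings more than 2 percentage points) (Monday's / Friday's / none)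
* amount of product at 30 h, in percent of the starting material charged, after Monday's

If the transfer between the phases is taken as equilibrated, reagent in the reaction phase stands as a constant part of the reagent still present. As a rough reckoning that sets aside the consumption of reagent and of protic impurity, product over quenched substrate is then taken to follow c(reagent in the second phase) over c(protic impurity) as charged. In the delta run, quenched substrate is what the two readings leave missing, and at 3.00 h product over it reads 0.990. Divided by the delta charge ratio, this gives the split number, the ratio of product to quenched substrate per unit of charge ratio, a selectivity factor read with the scatter of the readings: 0.884.

For the asked flask, my own reckoning gives product over quenched substrate of 1.94, so 66.0% of the reacted starting material becomes product, and y is put near that. Monday's transfer coefficient does not enter the split number, so by hand it gains nothing. Friday's doubles the ratio and raises the share to 79.5%, a gain of 14 percentage points, more than the margin.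

The forecast gives 56%, lower than this reckoning, with Friday's as the best change and 57% after Monday's: “Doubling transfer should add only a point or so, since the phases are near equilibrium.”

The flask gives 63.6%. The best change is Friday's, which adds 16 points, while Monday's ends at 63.8%, up by 0.16 points.

    reagent in the reaction phase ⇌ reagent in the second phase, rate k1*([reagent in the reaction phase] - [reagent in the second phase]/K1) per volume of the first phase (partition coefficient = 1.10, kL = 0.110 min⁻¹)
    starting material + protic impurity → quenched substrate (k = 0.0140 L mol⁻¹ min⁻¹)
    starting material + reagent in the reaction phase → product (k = 0.0290 L mol⁻¹ min⁻¹)
    reagent in the reaction phase → decomposed reagent (k = 9.80 × 10⁻⁴ min⁻¹)

In the flask, the rate of starting material into product over its rate into quenched substrate stands at 2.0 at 0.232 h and at 0.98 at 30.0 h, while the amounts at 30.0 h give product over quenched substrate of 1.89, beside the reckoned 1.94. The neighbouring flask with 0.42 M of starting material has the same charge ratio, hence the same reckoned 1.94, and it ends with 54.8% product and 28.4% quenched substrate, a ratio of 1.93, with 17% of its starting material left.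

All runs were generated by integration on assumed constants, noise included.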